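**Plan**

- Cuts, last bond first: the imide N–C bonds and C12–C13 (ammonolysis after an Evans syn-aldol); C8=C17 (Wittig on a C8 ketone); C6–C7 and C5–C10 together (intramolecular Diels–Alder); C8–C9 and C10–C20 (carbomagnesiation–carboxylation of a C9≡C10 alkyne); C1–C10 (acetylide plus epoxide); C4–C18 and C4–C19 (lactone enolate alkylations).
- Enabling feature: ring B (C5–C10) is a cyclohexane whose C8 carries the exocyclic methylene, i.e. a masked ketone, and whose C9 arm ends in O-12. Read backwards, C7=C8(O)–C9=C10 is a 2-oxy-diene that O-12 ties into a 2-methylene-3-alkylidene-tetrahydrofuran (temporary ring, locked s-cis); C5=C6 is the dienophile (activated by a removable 6-sulfonyl group); C1–C4 of ring A is the tether.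
- Forward order: chiral lactone → open C1–C5 chain with C2–Cl and quaternary C4 → alkylidene lactone → vinyl sulfone → methylenation → rings A and B in one step → desulfonylation and enol-ether hydrolysis (temporary ring opened) → exocyclic methylene, aldehyde → aldol → imide.
- Stereochemistry: C2 from (R)-γ-(trityloxymethyl)butyrolactone (inverted in the Appel step); C4 by anti alkylation of the lactone enolate; C5 and C10 in the cycloaddition, controlled by C2/C4 and by the diene geometry from syn-carbomagnesiation; C9 by axial protonation and equilibration; C12/C13 by the (R)-4-benzyloxazolidinone.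

Key step: step 15

Remark: atoms are called by the labdane numbers of the target (C-1 to C-20, imide carbons C-13 to C-16) in all intermediates; hydroxy ketone 22 is written in its open form although it may equilibrate with the cyclic hemiketal.

**Route**

Step 1
Reactants: 1 (R)-5-[(trityloxy)methyl]dihydrofuran-2(3H)-one
Product: 2 (3R,5R)-3-{[(triisopropylsilyl)oxy]methyl}-5-[(trityloxy)methyl]dihydrofuran-2(3H)-one (3,5-trans; the cis epimer converges in step 2)
Conditions: LDA, THF, −78 °C; (i-Pr)3SiOCH2Cl, −78 → −40 °C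
Reagents that add atoms: (triisopropylsiloxy)methyl chloride, CC(C)[Si](OCCl)(C(C)C)C(C)C
Why: Alkylation of a lactone lithium enolate with a reactive chloromethyl ether installs C-18 already as its TIPS ether; the new center is erased by the next enolization.

Step 2
Reactants: 2 (3R,5R)-3-{[(triisopropylsilyl)oxy]methyl}-5-[(trityloxy)methyl]dihydrofuran-2(3H)-one
Product: 3 (3S,5R)-3-methyl-3-{[(triisopropylsilyl)oxy]methyl}-5-[(trityloxy)methyl]dihydrofuran-2(3H)-one
Conditions: LDA, THF/DMPU, −78 °C; MeI, −78 °C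
Reagents that add atoms: iodomethane, CI
Why: The second alkylation of the γ-(trityloxymethyl)butyrolactone enolate should occur anti to the bulky CH2OTr group, so the quaternary C-4 is set with CH3 trans and CH2OTIPS cis to C-1 (sequential enolate dialkylation under 1,3-induction).

Step 3
Reactants: 3 (3S,5R)-3-methyl-3-{[(triisopropylsilyl)oxy]methyl}-5-[(trityloxy)methyl]dihydrofuran-2(3H)-one
Product: 4 (3S,5R)-5-(hydroxymethyl)-3-methyl-3-{[(triisopropylsilyl)oxy]methyl}dihydrofuran-2(3H)-one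
Conditions: TsOH·H2O (cat.), MeOH/CH2Cl2, rt
Reagents that add atoms: none
Why: Acid-catalysed solvolysis of the trityl ether through the trityl cation should leave the primary TIPS ether and the lactone untouched.

Step 4
Reactants: 4 (3S,5R)-5-(hydroxymethyl)-3-methyl-3-{[(triisopropylsilyl)oxy]methyl}dihydrofuran-2(3H)-one
Product: 5 [(2R,4S)-4-methyl-5-oxo-4-{[(triisopropylsilyl)oxy]methyl}tetrahydrofuran-2-yl]methyl 4-methylbenzenesulfonate
Conditions: TsCl, pyridine, DMAP (cat.), CH2Cl2, 0 °C → rt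
Reagents that add atoms: p-toluenesulfonyl chloride, Cc1ccc(cc1)S(Cl)(=O)=O
Why: Routine sulfonylation of the only free (primary) hydroxyl turns C-1 into an electrophile.

Step 5
Reactants: 5 [(2R,4S)-4-methyl-5-oxo-4-{[(triisopropylsilyl)oxy]methyl}tetrahydrofuran-2-yl]methyl 4-methylbenzenesulfonate
Product: 6 methyl (2S)-2-methyl-3-[(2R)-oxiran-2-yl]-2-{[(triisopropylsilyl)oxy]methyl}propanoate
Conditions: NaOMe, MeOH, 0 °C → rt
Reagents that add atoms: sodium methoxide, [Na+].[O-]C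
Why: Methanolysis of the lactone frees the C-2 alkoxide, which closes the C-1/C-2 epoxide by 3-exo-tet displacement of tosylate with retention at C-2 (the known lactone tosylate to epoxy ester conversion).

Step 6
Reactants: 6 methyl (2S)-2-methyl-3-[(2R)-oxiran-2-yl]-2-{[(triisopropylsilyl)oxy]methyl}propanoate; 7 tert-butyl(but-3-yn-1-yloxy)dimethylsilane
Product: 9 (3S,5S)-5-{5-[(tert-butyldimethylsilyl)oxy]pent-2-yn-1-yl}-3-methyl-3-{[(triisopropylsilyl)oxy]methyl}dihydrofuran-2(3H)-one, via open-chain hydroxy ester 8 (not isolated)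
Conditions: 7, n-BuLi, THF, −78 °C; BF3·OEt2; then 6, −78 °C; NH4Cl; PPTS (cat.), CH2Cl2, rt
Reagents that add atoms: none
Why: BF3-promoted opening of the terminal epoxide by the lithium acetylide at the unhindered C-1 forms the C1–C10 bond without touching the pivalate-like ester, and the γ-hydroxy ester relactonizes, which stores C-2–O and C-5 in one ring.

Step 7
Reactants: 9 (3S,5S)-5-{5-[(tert-butyldimethylsilyl)oxy]pent-2-yn-1-yl}-3-methyl-3-{[(triisopropylsilyl)oxy]methyl}dihydrofuran-2(3H)-one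
Product: 10 (3S,5S)-5-{5-[(tert-butyldimethylsilyl)oxy]pent-2-yn-1-yl}-3-methyl-3-{[(triisopropylsilyl)oxy]methyl}tetrahydrofuran-2-ol (both anomers)
Conditions: i-Bu2AlH, CH2Cl2, −78 °C; Rochelle salt
Reagents that add atoms: none
Why: Partial reduction of the lactone stops at the lactol because the tetrahedral aluminate is stable at −78 °C.

Step 8
Reactants: 10 (3S,5S)-5-{5-[(tert-butyldimethylsilyl)oxy]pent-2-yn-1-yl}-3-methyl-3-{[(triisopropylsilyl)oxy]methyl}tetrahydrofuran-2-ol
Product: 11 (3R,5S)-10-[(tert-butyldimethylsilyl)oxy]-3-methyl-3-{[(triisopropylsilyl)oxy]methyl}dec-1-en-7-yn-5-ol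
Conditions: Ph3PCH3Br, KHMDS, THF, 0 °C → rt
Reagents that add atoms: methyltriphenylphosphonium bromide, C[P+](c1ccccc1)(c1ccccc1)c1ccccc1.[Br-]
Why: Wittig methylenation of the open hydroxy-aldehyde form masks C-5 as a vinyl group that cannot isomerize (C-4 is quaternary) and frees the C-2 hydroxyl.

Step 9
Reactants: 11 (3R,5S)-10-[(tert-butyldimethylsilyl)oxy]-3-methyl-3-{[(triisopropylsilyl)oxy]methyl}dec-1-en-7-yn-5-ol
Product: 12 tert-butyl{[(6R,8R)-6-chloro-8-methyl-8-{[(triisopropylsilyl)oxy]methyl}dec-9-en-3-yn-1-yl]oxy}dimethylsilane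
Conditions: PPh3, CCl4, CH2Cl2, 40 °C
Reagents that add atoms: carbon tetrachloride, ClC(Cl)(Cl)Cl
Why: Appel reaction; SN2 attack of chloride on the alkoxyphosphonium ion inverts C-2 to the configuration of the target (the later equatorial 2α-chloride).

Step 10
Reactants: 12 tert-butyl{[(6R,8R)-6-chloro-8-methyl-8-{[(triisopropylsilyl)oxy]methyl}dec-9-en-3-yn-1-yl]oxy}dimethylsilane
Product: 13 (6R,8R)-6-chloro-8-methyl-8-{[(triisopropylsilyl)oxy]methyl}dec-9-en-3-yn-1-ol
Conditions: CSA (10 mol %), MeOH/CH2Cl2, 0 °C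
Reagents that add atoms: none
Why: A primary TBS ether is methanolysed far faster than the hindered neopentyl TIPS ether, which exposes the homopropargylic C-12 hydroxyl.

Step 11
Reactants: 13 (6R,8R)-6-chloro-8-methyl-8-{[(triisopropylsilyl)oxy]methyl}dec-9-en-3-yn-1-ol
Product: 16 (3E)-3-[(4R,6R)-4-chloro-6-methyl-6-{[(triisopropylsilyl)oxy]methyl}oct-7-en-2-ylidene]dihydrofuran-2(3H)-one, via alkenylmagnesium alkoxide 14 (not isolated), via hydroxy acid 15 (not isolated)
Conditions: Fe(acac)3 (15 mol %), MeMgBr (5 equiv), THF, −20 → 0 °C; CO2, −20 °C → rt; 1 M HCl; TsOH·H2O (cat.), CH2Cl2, rt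
Reagents that add atoms: methylmagnesium bromide, C[Mg]Br; carbon dioxide, O=C=O
Why: Alkoxide-directed iron-catalysed syn-carbomagnesiation of the homopropargylic alcohol puts CH3 on the distal C-10 and magnesium on C-9 (five-membered chelate); carboxylation with retention and lactonization then give the alkylidene lactone with the C-20 methyl cis to the carbonyl and C-1 cis to C-11.

Step 12
Reactants: 16 (3E)-3-[(4R,6R)-4-chloro-6-methyl-6-{[(triisopropylsilyl)oxy]methyl}oct-7-en-2-ylidene]dihydrofuran-2(3H)-one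
Product: 17 (2S,4R,6E)-4-chloro-2-methyl-6-(2-oxodihydrofuran-3(2H)-ylidene)-2-{[(triisopropylsilyl)oxy]methyl}heptanal
Conditions: OsO4 (2 mol %), NaIO4, 2,6-lutidine, dioxane/H2O, rt
Reagents that add atoms: osmium tetroxide, O=[Os](=O)(=O)=O; sodium periodate, [Na+].[O-]I(=O)(=O)=O
Why: Lemieux–Johnson cleavage should take the monosubstituted vinyl group and leave the tetrasubstituted, electron-poor alkylidene lactone, giving the non-enolizable C-5 aldehyde.

Step 13
Reactants: 17 (2S,4R,6E)-4-chloro-2-methyl-6-(2-oxodihydrofuran-3(2H)-ylidene)-2-{[(triisopropylsilyl)oxy]methyl}heptanal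
Product: 18 (3E)-3-[(4R,6R,7E)-4-chloro-6-methyl-8-(phenylsulfonyl)-6-{[(triisopropylsilyl)oxy]methyl}oct-7-en-2-ylidene]dihydrofuran-2(3H)-one
Conditions: (EtO)2P(O)CH2SO2Ph (1.3 equiv), LiHMDS (1.2 equiv), THF, −78 → 0 °C
Reagents that add atoms: diethyl [(phenylsulfonyl)methyl]phosphonate, CCOP(=O)(CS(=O)(=O)c1ccccc1)OCC
Why: Horner–Wadsworth–Emmons olefination with the sulfonyl-stabilized phosphonate gives the (E)-vinyl sulfone; no excess base is used, so vinylogous E1cB loss of HCl from C-1/C-2 is avoided.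

Step 14
Reactants: 18 (3E)-3-[(4R,6R,7E)-4-chloro-6-methyl-8-(phenylsulfonyl)-6-{[(triisopropylsilyl)oxy]methyl}oct-7-en-2-ylidene]dihydrofuran-2(3H)-one
Product: 19 (3E)-3-[(4R,6R,7E)-4-chloro-6-methyl-8-(phenylsulfonyl)-6-{[(triisopropylsilyl)oxy]methyl}oct-7-en-2-ylidene]-2-methylenetetrahydrofuran
Conditions: Cp2Ti(μ-CH2)(μ-Cl)AlMe2 (Tebbe reagent), pyridine, THF/toluene, −40 → 0 °C; filtration through basic alumina, used at once
Reagents that add atoms: Tebbe reagent Cp2Ti(μ-CH2)(μ-Cl)AlMe2, C[Al-]1(C)C[Ti]([Cl+]1)(C1C=CC=C1)C1C=CC=C1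
Why: Tebbe methylenation of the lactone carbonyl through an oxatitanacyclobutane gives the exocyclic enol ether (C-7), which completes the s-cis-locked 2-alkoxy diene C7=C8–C9=C10.

Step 15
Reactants: 19 (3E)-3-[(4R,6R,7E)-4-chloro-6-methyl-8-(phenylsulfonyl)-6-{[(triisopropylsilyl)oxy]methyl}oct-7-en-2-ylidene]-2-methylenetetrahydrofuran
Product: 20 2α-chloro-6α-(phenylsulfonyl)-18-[(triisopropylsilyl)oxy]-8,12-epoxy-13,14,15,16,17-pentanorlabd-8-ene (trans-decalin with 5α-H and 10β-CH3; 4,5-dihydrofuran fused at C8=C9)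
Conditions: toluene (5 mM), BHT, solid K2CO3, base-washed sealed tube, 110 °C
Reagents that add atoms: none
Why: Thermal, concerted but asynchronous [4+2] cycloaddition of normal electron demand between the electron-rich 2-alkoxy diene C7=C8–C9=C10 (held s-cis because C8 and C9 are ring atoms of the 2-methylene-3-alkylidene-tetrahydrofuran) and the (E)-vinyl sulfone C5=C6, with the C5–C10 bond the more advanced; the closest known reaction type is the intramolecular Diels–Alder reaction of 1,7,9-decatrienes with a terminal sulfonyl or nitro group on the dienophile. Ring B is closed as the new cyclohexene by the cycloaddition itself (bonds C6–C7 and C5–C10), and ring A is closed in the fused mode by the four-carbon tether C1–C4 between diene terminus C10 and dienophile carbon C5, which also enforces the regiochemistry against the electronic bias of the alkoxy group. C10 and C5 should come out trans (C20 methyl β, H-5 α) because the tether is the outside and the methyl the inside substituent of the diene terminus and the transition state with the tether exo and the sulfonyl group endo is used; the tether-endo (cis-decalin) alternative would push the quaternary C4 under the C11 methylene on C9, which acts as a steric directing group. The absolute sense follows from the chair-like tether with the C2 chlorine equatorial and the C4 methyl axial; attack on the other diene face would set chlorine, CH2OTIPS and the C20 methyl 1,3-diaxial. The 6α-sulfonyl center is incidental and is removed in step 16. The step needs trans over cis ring fusion, one π-face, and cycloaddition faster than a 1,5-hydrogen shift or acid-induced isomerization of the dienol ether; sulfonyl activation, the locked s-cis diene, high dilution and the base-washed vessel are meant to secure this.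

Step 16
Reactants: 20 2α-chloro-6α-(phenylsulfonyl)-18-[(triisopropylsilyl)oxy]-8,12-epoxy-13,14,15,16,17-pentanorlabd-8-ene
Product: 22 2α-chloro-12-hydroxy-18-[(triisopropylsilyl)oxy]-13,14,15,16,17-pentanorlabdan-8-one (9α-H), via desulfonylated enol ether 21 (not isolated)
Conditions: 6% Na(Hg), Na2HPO4, MeOH/THF, −20 °C → rt; then 1 M HCl, THF, rt
Reagents that add atoms: water, O
Why: Electron-transfer cleavage of the secondary alkyl phenyl sulfone (vinyl sulfone used as an ethylene equivalent) removes the activating group without touching the alkyl chloride; aqueous acid then hydrolyses the cyclic enol ether with axial α-face protonation of C-9 anti to the C-10 methyl, opening the temporary ring to the C-8 ketone and the C-12 alcohol.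

Step 17
Reactants: 22 2α-chloro-12-hydroxy-18-[(triisopropylsilyl)oxy]-13,14,15,16,17-pentanorlabdan-8-one
Product: 23 2α-chloro-18-[(triisopropylsilyl)oxy]-13,14,15,16-tetranorlabd-8(17)-en-12-ol
Conditions: Ph3PCH3Br (5 equiv), KOt-Bu (4.8 equiv), toluene, rt → 70 °C
Reagents that add atoms: methyltriphenylphosphonium bromide, C[P+](c1ccccc1)(c1ccccc1)c1ccccc1.[Br-]
Why: Wittig methylenation of the hindered C-8 ketone with excess ylide installs C-17; any C-9 epimer equilibrates under the basic conditions to the equatorial 9β side chain, and the equatorial chloride has no anti-periplanar hydrogen for E2.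

Step 18
Reactants: 23 2α-chloro-18-[(triisopropylsilyl)oxy]-13,14,15,16-tetranorlabd-8(17)-en-12-ol
Product: 24 2α-chloro-18-[(triisopropylsilyl)oxy]-13,14,15,16-tetranorlabd-8(17)-en-12-al
Conditions: Dess–Martin periodinane, NaHCO3, CH2Cl2, 0 °C → rt
Reagents that add atoms: none
Why: Buffered Dess–Martin oxidation of the primary alcohol gives the C-12 aldehyde without acid that could isomerize the exocyclic alkene.

Step 19
Reactants: 25 (R)-4-benzyl-1,3-oxazolidin-2-one; 26 methyl 4-chloro-4-oxobutanoate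
Product: 27 methyl 4-[(4R)-4-benzyl-2-oxo-1,3-oxazolidin-3-yl]-4-oxobutanoate
Conditions: n-BuLi, THF, −78 °C; then 26, −78 → 0 °C
Reagents that add atoms: none
Why: N-Acylation of the lithiated oxazolidinone by the acid chloride is the standard entry to Evans imides.

Step 20
Reactants: 27 methyl 4-[(4R)-4-benzyl-2-oxo-1,3-oxazolidin-3-yl]-4-oxobutanoate; 24 2α-chloro-18-[(triisopropylsilyl)oxy]-13,14,15,16-tetranorlabd-8(17)-en-12-al
Product: 29 methyl (3R,4S)-3-{[(4R)-4-benzyl-2-oxo-1,3-oxazolidin-3-yl]carbonyl}-4-hydroxy-5-{2α-chloro-18-[(triisopropylsilyl)oxy]-13,14,15,16-tetranorlabd-8(17)-en-11-yl}pentanoate (12S;13R syn-aldol adduct), via boron Z-enolate 28 (not isolated)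
Conditions: 27, Bu2BOTf, i-Pr2NEt, CH2Cl2, −78 → 0 °C; then 24, −78 → 0 °C; pH 7 buffer, MeOH, 30% H2O2, 0 °C
Reagents that add atoms: none
Why: Evans syn-aldol reaction; the imide (not the ester) is enolized to the Z boron enolate, and the closed chair transition state with the (R)-benzyl auxiliary should set 13R and 12S regardless of the remote decalin.

Step 21
Reactants: 29 methyl (3R,4S)-3-{[(4R)-4-benzyl-2-oxo-1,3-oxazolidin-3-yl]carbonyl}-4-hydroxy-5-{2α-chloro-18-[(triisopropylsilyl)oxy]-13,14,15,16-tetranorlabd-8(17)-en-11-yl}pentanoate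
Product: 30 18-O-(triisopropylsilyl)haterumaimide J
Conditions: NH3 (7 M in MeOH), THF, 0 °C → rt
Reagents that add atoms: ammonia, N
Why: Ammonolysis of the activated exocyclic acyl group, assisted by the β-hydroxyl, followed by 5-exo-trig attack of the primary amide on the γ-methyl ester should close the succinimide and release the auxiliary; a γ-lactone formed first from the C-12 hydroxyl and the ester would converge on the same imide.

Step 22
Reactants: 30 18-O-(triisopropylsilyl)haterumaimide J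
Product: 31 haterumaimide J
Conditions: HF·pyridine, pyridine, THF, 0 °C → rt
Reagents that add atoms: none
Why: Buffered fluoride cleavage of the primary TIPS ether is non-basic, so the epimerizable C-13, the β-hydroxy imide and the exocyclic alkene should survive.

**Compound list**

1 | (R)-5-[(trityloxy)methyl]dihydrofuran-2(3H)-one | O=C1CC[C@@H](O1)COC(c1ccccc1)(c1ccccc1)c1ccccc1 | starting material
2 | (3R,5R)-3-{[(triisopropylsilyl)oxy]methyl}-5-[(trityloxy)methyl]dihydrofuran-2(3H)-one | O=C1[C@@H](CO[Si](C(C)C)(C(C)C)C(C)C)C[C@@H](O1)COC(c1ccccc1)(c1ccccc1)c1ccccc1 | intermediate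
3 | (3S,5R)-3-methyl-3-{[(triisopropylsilyl)oxy]methyl}-5-[(trityloxy)methyl]dihydrofuran-2(3H)-one | O=C1[C@](C)(CO[Si](C(C)C)(C(C)C)C(C)C)C[C@@H](O1)COC(c1ccccc1)(c1ccccc1)c1ccccc1 | intermediate
4 | (3S,5R)-5-(hydroxymethyl)-3-methyl-3-{[(triisopropylsilyl)oxy]methyl}dihydrofuran-2(3H)-one | O=C1[C@](C)(CO[Si](C(C)C)(C(C)C)C(C)C)C[C@@H](O1)CO | intermediate
5 | [(2R,4S)-4-methyl-5-oxo-4-{[(triisopropylsilyl)oxy]methyl}tetrahydrofuran-2-yl]methyl 4-methylbenzenesulfonate | O=C1[C@](C)(CO[Si](C(C)C)(C(C)C)C(C)C)C[C@@H](O1)COS(=O)(=O)c1ccc(C)cc1 | intermediate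
6 | methyl (2S)-2-methyl-3-[(2R)-oxiran-2-yl]-2-{[(triisopropylsilyl)oxy]methyl}propanoate | COC(=O)[C@](C)(CO[Si](C(C)C)(C(C)C)C(C)C)C[C@@H]1CO1 | intermediate
7 | tert-butyl(but-3-yn-1-yloxy)dimethylsilane | C#CCCO[Si](C)(C)C(C)(C)C | starting material
8 | methyl (2S,4S)-9-[(tert-butyldimethylsilyl)oxy]-4-hydroxy-2-methyl-2-{[(triisopropylsilyl)oxy]methyl}non-6-ynoate | COC(=O)[C@](C)(CO[Si](C(C)C)(C(C)C)C(C)C)C[C@@H](O)CC#CCCO[Si](C)(C)C(C)(C)C | intermediate
9 | (3S,5S)-5-{5-[(tert-butyldimethylsilyl)oxy]pent-2-yn-1-yl}-3-methyl-3-{[(triisopropylsilyl)oxy]methyl}dihydrofuran-2(3H)-one | O=C1[C@](C)(CO[Si](C(C)C)(C(C)C)C(C)C)C[C@@H](O1)CC#CCCO[Si](C)(C)C(C)(C)C | intermediate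
10 | (3S,5S)-5-{5-[(tert-butyldimethylsilyl)oxy]pent-2-yn-1-yl}-3-methyl-3-{[(triisopropylsilyl)oxy]methyl}tetrahydrofuran-2-ol | OC1[C@](C)(CO[Si](C(C)C)(C(C)C)C(C)C)C[C@@H](O1)CC#CCCO[Si](C)(C)C(C)(C)C | intermediate
11 | (3R,5S)-10-[(tert-butyldimethylsilyl)oxy]-3-methyl-3-{[(triisopropylsilyl)oxy]methyl}dec-1-en-7-yn-5-ol | C=C[C@](C)(CO[Si](C(C)C)(C(C)C)C(C)C)C[C@@H](O)CC#CCCO[Si](C)(C)C(C)(C)C | intermediate
12 | tert-butyl{[(6R,8R)-6-chloro-8-methyl-8-{[(triisopropylsilyl)oxy]methyl}dec-9-en-3-yn-1-yl]oxy}dimethylsilane | C=C[C@](C)(CO[Si](C(C)C)(C(C)C)C(C)C)C[C@H](Cl)CC#CCCO[Si](C)(C)C(C)(C)C | intermediate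
13 | (6R,8R)-6-chloro-8-methyl-8-{[(triisopropylsilyl)oxy]methyl}dec-9-en-3-yn-1-ol | C=C[C@](C)(CO[Si](C(C)C)(C(C)C)C(C)C)C[C@H](Cl)CC#CCCO | intermediate
14 | five-membered oxamagnesacycle from syn addition of CH3 and Mg across C9≡C10 of 13 | C=C[C@](C)(CO[Si](C(C)C)(C(C)C)C(C)C)C[C@H](Cl)C/C(C)=C1\CCO[Mg]1 | intermediate
15 | (2E,5R,7R)-5-chloro-2-(2-hydroxyethyl)-3,7-dimethyl-7-{[(triisopropylsilyl)oxy]methyl}nona-2,8-dienoic acid | C=C[C@](C)(CO[Si](C(C)C)(C(C)C)C(C)C)C[C@H](Cl)C/C(C)=C(\CCO)C(=O)O | intermediate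
16 | (3E)-3-[(4R,6R)-4-chloro-6-methyl-6-{[(triisopropylsilyl)oxy]methyl}oct-7-en-2-ylidene]dihydrofuran-2(3H)-one | C=C[C@](C)(CO[Si](C(C)C)(C(C)C)C(C)C)C[C@H](Cl)C/C(C)=C1\CCOC1=O | intermediate
17 | (2S,4R,6E)-4-chloro-2-methyl-6-(2-oxodihydrofuran-3(2H)-ylidene)-2-{[(triisopropylsilyl)oxy]methyl}heptanal | O=C[C@](C)(CO[Si](C(C)C)(C(C)C)C(C)C)C[C@H](Cl)C/C(C)=C1\CCOC1=O | intermediate
18 | (3E)-3-[(4R,6R,7E)-4-chloro-6-methyl-8-(phenylsulfonyl)-6-{[(triisopropylsilyl)oxy]methyl}oct-7-en-2-ylidene]dihydrofuran-2(3H)-one | O=S(=O)(/C=C/[C@](C)(CO[Si](C(C)C)(C(C)C)C(C)C)C[C@H](Cl)C/C(C)=C1\CCOC1=O)c1ccccc1 | intermediate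
19 | (3E)-3-[(4R,6R,7E)-4-chloro-6-methyl-8-(phenylsulfonyl)-6-{[(triisopropylsilyl)oxy]methyl}oct-7-en-2-ylidene]-2-methylenetetrahydrofuran | O=S(=O)(/C=C/[C@](C)(CO[Si](C(C)C)(C(C)C)C(C)C)C[C@H](Cl)C/C(C)=C1\CCOC1=C)c1ccccc1 | intermediate
20 | 2α-chloro-6α-(phenylsulfonyl)-18-[(triisopropylsilyl)oxy]-8,12-epoxy-13,14,15,16,17-pentanorlabd-8-ene | O1CCC2=C1C[C@H](S(=O)(=O)c1ccccc1)[C@H]3[C@](C)(CO[Si](C(C)C)(C(C)C)C(C)C)C[C@H](Cl)C[C@]23C | intermediate
21 | 2α-chloro-18-[(triisopropylsilyl)oxy]-8,12-epoxy-13,14,15,16,17-pentanorlabd-8-ene | O1CCC2=C1CC[C@H]3[C@](C)(CO[Si](C(C)C)(C(C)C)C(C)C)C[C@H](Cl)C[C@]23C | intermediate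
22 | 2α-chloro-12-hydroxy-18-[(triisopropylsilyl)oxy]-13,14,15,16,17-pentanorlabdan-8-one | O=C1CC[C@H]2[C@](C)(CO[Si](C(C)C)(C(C)C)C(C)C)C[C@H](Cl)C[C@]2(C)[C@H]1CCO | intermediate
23 | 2α-chloro-18-[(triisopropylsilyl)oxy]-13,14,15,16-tetranorlabd-8(17)-en-12-ol | C=C1CC[C@H]2[C@](C)(CO[Si](C(C)C)(C(C)C)C(C)C)C[C@H](Cl)C[C@]2(C)[C@H]1CCO | intermediate
24 | 2α-chloro-18-[(triisopropylsilyl)oxy]-13,14,15,16-tetranorlabd-8(17)-en-12-al | C=C1CC[C@H]2[C@](C)(CO[Si](C(C)C)(C(C)C)C(C)C)C[C@H](Cl)C[C@]2(C)[C@H]1CC=O | intermediate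
25 | (R)-4-benzyl-1,3-oxazolidin-2-one | O=C1N[C@H](Cc2ccccc2)CO1 | starting material
26 | methyl 4-chloro-4-oxobutanoate | COC(=O)CCC(Cl)=O | starting material
27 | methyl 4-[(4R)-4-benzyl-2-oxo-1,3-oxazolidin-3-yl]-4-oxobutanoate | COC(=O)CCC(=O)N1[C@H](Cc2ccccc2)COC1=O | intermediate
28 | dibutylboron (Z)-enolate of 27 | COC(=O)C/C=C(\OB(CCCC)CCCC)N1[C@H](Cc2ccccc2)COC1=O | intermediate
29 | methyl (3R,4S)-3-{[(4R)-4-benzyl-2-oxo-1,3-oxazolidin-3-yl]carbonyl}-4-hydroxy-5-{2α-chloro-18-[(triisopropylsilyl)oxy]-13,14,15,16-tetranorlabd-8(17)-en-11-yl}pentanoate | C=C1CC[C@H]2[C@](C)(CO[Si](C(C)C)(C(C)C)C(C)C)C[C@H](Cl)C[C@]2(C)[C@H]1C[C@H](O)[C@@H](CC(=O)OC)C(=O)N1[C@H](Cc2ccccc2)COC1=O | intermediate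
30 | 18-O-(triisopropylsilyl)haterumaimide J | C=C1CC[C@H]2[C@](C)(CO[Si](C(C)C)(C(C)C)C(C)C)C[C@H](Cl)C[C@]2(C)[C@H]1C[C@H](O)[C@H]1CC(=O)NC1=O | intermediate
31 | haterumaimide J | C=C1CC[C@H]2[C@](C)(CO)C[C@H](Cl)C[C@]2(C)[C@H]1C[C@H](O)[C@H]1CC(=O)NC1=O | target

**Step count**

Total: 22 steps. Longest linear sequence: 21 steps (steps 1–18 and 20–22); step 19 is a one-step branch.

**Steps most likely to fail**

Step 15. The tether-endo transition state may compete and give the cis-fused decalin, and the dienol ether may isomerize or undergo a 1,5-hydrogen shift before it cyclizes. The fallback inverts the dienophile geometry, so that the transition state with both tether and sulfonyl group exo leads to the same trans ring fusion. It sets out from aldehyde 17: Ohira–Bestmann homologation should give the terminal alkyne F1; base-catalysed anti addition of thiophenol gives the (Z)-vinyl sulfide F2; oxidation (oxone) gives the (Z)-vinyl sulfone F3; Tebbe methylenation gives the (Z)-triene F4; heating as in step 15 gives the 6β-sulfonyl tricycle F5, which under the conditions of step 16 loses the sulfonyl group and comes back to the route at 22.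

Step 11. Low-valent iron–methyl species may reduce, eliminate or couple the secondary C–Cl bond, and the hindered alkenylmagnesium may be carboxylated incompletely. The fallback moves the chlorination behind the carbometalation. It sets out from alcohol 11: NaH and 4-methoxybenzyl chloride give the PMB ether F6; CSA in MeOH/CH2Cl2 at 0 °C, as in step 10, gives the homopropargylic alcohol F7; the same carbomagnesiation, carboxylation and lactonization give the alkylidene lactone PMB ether F8; DDQ gives the C-2 alcohol F9; Appel chlorination with inversion then comes back to the route at 16.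

Step 21. Ammonia may attack the endocyclic carbamate carbonyl, over-ammonolysis may give the diamide, and C-13 may epimerize or the aldol may revert. The fallback separates auxiliary removal from nitrogen introduction. It sets out from 29: LiOH/H2O2 cleaves the auxiliary to the carboxylic acid F10; EDC, HOBt and NH4Cl/i-Pr2NEt give the primary amide F11; catalytic K2CO3 in MeOH closes the imide onto the methyl ester and comes back to the route at 30.

**Further compounds**

F1 | step 15 | (3E)-3-[(4R,6R)-4-chloro-6-methyl-6-{[(triisopropylsilyl)oxy]methyl}oct-7-yn-2-ylidene]dihydrofuran-2(3H)-one | C#C[C@](C)(CO[Si](C(C)C)(C(C)C)C(C)C)C[C@H](Cl)C/C(C)=C1\CCOC1=O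
F2 | step 15 | (3E)-3-[(4R,6R,7Z)-4-chloro-6-methyl-8-(phenylsulfanyl)-6-{[(triisopropylsilyl)oxy]methyl}oct-7-en-2-ylidene]dihydrofuran-2(3H)-one | c1ccccc1S/C=C\[C@](C)(CO[Si](C(C)C)(C(C)C)C(C)C)C[C@H](Cl)C/C(C)=C1\CCOC1=O
F3 | step 15 | (3E)-3-[(4R,6R,7Z)-4-chloro-6-methyl-8-(phenylsulfonyl)-6-{[(triisopropylsilyl)oxy]methyl}oct-7-en-2-ylidene]dihydrofuran-2(3H)-one | O=S(=O)(c1ccccc1)/C=C\[C@](C)(CO[Si](C(C)C)(C(C)C)C(C)C)C[C@H](Cl)C/C(C)=C1\CCOC1=O
F4 | step 15 | (3E)-3-[(4R,6R,7Z)-4-chloro-6-methyl-8-(phenylsulfonyl)-6-{[(triisopropylsilyl)oxy]methyl}oct-7-en-2-ylidene]-2-methylenetetrahydrofuran | O=S(=O)(c1ccccc1)/C=C\[C@](C)(CO[Si](C(C)C)(C(C)C)C(C)C)C[C@H](Cl)C/C(C)=C1\CCOC1=C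
F5 | step 15 | 2α-chloro-6β-(phenylsulfonyl)-18-[(triisopropylsilyl)oxy]-8,12-epoxy-13,14,15,16,17-pentanorlabd-8-ene | O1CCC2=C1C[C@@H](S(=O)(=O)c1ccccc1)[C@H]3[C@](C)(CO[Si](C(C)C)(C(C)C)C(C)C)C[C@H](Cl)C[C@]23C
F6 | step 11 | tert-butyl{[(6S,8R)-6-[(4-methoxybenzyl)oxy]-8-methyl-8-{[(triisopropylsilyl)oxy]methyl}dec-9-en-3-yn-1-yl]oxy}dimethylsilane | C=C[C@](C)(CO[Si](C(C)C)(C(C)C)C(C)C)C[C@@H](OCc1ccc(OC)cc1)CC#CCCO[Si](C)(C)C(C)(C)C
F7 | step 11 | (6S,8R)-6-[(4-methoxybenzyl)oxy]-8-methyl-8-{[(triisopropylsilyl)oxy]methyl}dec-9-en-3-yn-1-ol | C=C[C@](C)(CO[Si](C(C)C)(C(C)C)C(C)C)C[C@@H](OCc1ccc(OC)cc1)CC#CCCO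
F8 | step 11 | (3E)-3-[(4S,6R)-4-[(4-methoxybenzyl)oxy]-6-methyl-6-{[(triisopropylsilyl)oxy]methyl}oct-7-en-2-ylidene]dihydrofuran-2(3H)-one | C=C[C@](C)(CO[Si](C(C)C)(C(C)C)C(C)C)C[C@@H](OCc1ccc(OC)cc1)C/C(C)=C1\CCOC1=O
F9 | step 11 | (3E)-3-[(4S,6R)-4-hydroxy-6-methyl-6-{[(triisopropylsilyl)oxy]methyl}oct-7-en-2-ylidene]dihydrofuran-2(3H)-one | C=C[C@](C)(CO[Si](C(C)C)(C(C)C)C(C)C)C[C@@H](O)C/C(C)=C1\CCOC1=O
F10 | step 21 | (2R)-2-[(1S)-1-hydroxy-2-{2α-chloro-18-[(triisopropylsilyl)oxy]-13,14,15,16-tetranorlabd-8(17)-en-11-yl}ethyl]-4-methoxy-4-oxobutanoic acid | C=C1CC[C@H]2[C@](C)(CO[Si](C(C)C)(C(C)C)C(C)C)C[C@H](Cl)C[C@]2(C)[C@H]1C[C@H](O)[C@@H](CC(=O)OC)C(=O)O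
F11 | step 21 | methyl (3R,4S)-3-carbamoyl-4-hydroxy-5-{2α-chloro-18-[(triisopropylsilyl)oxy]-13,14,15,16-tetranorlabd-8(17)-en-11-yl}pentanoate | C=C1CC[C@H]2[C@](C)(CO[Si](C(C)C)(C(C)C)C(C)C)C[C@H](Cl)C[C@]2(C)[C@H]1C[C@H](O)[C@@H](CC(=O)OC)C(N)=O
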